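## The problem

Ring atoms are numbered C1(=O), C2(OH), C3(side chain), C4(=O), C5(OMe), C6(H). The chain is C1'–C13', with the acetate on O2' of the (R)-configured C2'.

- There is one ring and one stereocentre, so nothing has to be closed. The task is to join a C13 chain to the right carbon of a 1,2,4,5-tetraoxygenated ring and to tell like groups apart.
- C3 and C6 are both α-carbons of vinylogous acid units, and O2 and O5 differ only as OH and OCH3. Regiochemistry at carbon and at oxygen is therefore one problem, not two.
- C2' is isolated. No other stereo-element can control it, and its carbon neighbours C1' and C3' are both CH2 groups of large residues. A catalyst or enzyme has little to read, so the centre is better imported than made.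
- Two hydroxyl groups compete for the acetyl group, which must end on the less acidic O2'.
- The acetate is β to ring carbon C3, so base can remove a C1' proton through the quinone methide tautomer and expel acetate; alkoxide cleaves or shifts the ester, nucleophiles exchange the C5 methoxy group, and hydrides and organometallics attack the quinone.
- The feature that opens the key step is twofold: without the methyl carbon on O5 the ring is that of 2,5-dihydroxy-1,4-benzoquinone (3), whose C3–H and C6–H are exchanged by the C2 axis and are radical-accepting quinone C–H positions, and the fragment C1'–C13' with O2' is (R)-3-hydroxytetradecanoic acid (1) less its carboxyl carbon, C1' being C2 of the acid.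

## Retrosynthesis

**O5–CH3 (6 ⇒ 5).** The first cut removes the methyl carbon from O5 of 6.
- It is preferred to carrying O2 in masked form. It uncovers the hidden symmetry of the ring, and a protecting group on O2 would have to be removed beside a β-acetoxy quinone.
- Compound 5 is simpler by one differentiation: its two hydroxyl groups are told apart only by the chain at C3.
- The forward reaction must etherify O5, leave O2 free and spare the acetate.
- The chain just installed is the control element. It shields C2 against addition–elimination and would twist a C2 methoxy group out of conjugation.

**C3–C1' (5 ⇒ 2 + 3, by way of radical 4).**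
- Cutting C1'–C2' or C2'–C3' would mean creating the stereocentre during the coupling, between two similar CH2 groups. Cutting C3–C1' leaves C2' a spectator.
- Cutting homolytically at the quinone oxidation level, not heterolytically at the arene level, removes every O-protecting group and the closing oxidation.
- Radical 4 is traced back to acid 2 by adding CO2, a traceless handle.
- Compound 5 has 21 carbons and all functions of the target but one methyl. It falls into the six-carbon symmetric commodity 3 and the chiral-pool derivative 2.
- Three things are asked of the forward reaction: capture of 4 by 3 faster than its 1,2-acyloxy shift, one substitution and not two, and an oxidant that turns over the adduct radical but spares the enol units of the ring.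

**O2'–C(=O)CH3 (2 ⇒ 1).**
- The acetyl group goes on before the coupling, when the carbinol of 1 is the only alcohol present. The choice between O2' and the ring hydroxyl groups therefore never arises.
- The ester also shields the β-oxygen from the oxidant of the key step.
- Compound 1 is the (R)-3-hydroxyacyl unit of fatty acid biosynthesis, from which O2' of the natural product presumably derives.
- The forward reaction only has to avoid base.

## Roads not taken

**Alternative 1:** the cut is again C3–C1', but heterolytic and at the arene level.
- Forward step: 1,2,4,5-tetramethoxybenzene A1 is lithiated. It opens (R)-2-undecyloxirane A2 at the CH2 terminus to give (R)-1-(2,3,5,6-tetramethoxyphenyl)tridecan-2-ol A3. Acetylation, cerium(IV) oxidation and selective loss of one of the two remaining O-methyl groups follow.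
- This is the route most chemists would draw first, and each step has precedent.
- Against it: four methyl groups are carried in order to remove three. The OH/OMe problem is only postponed to the last step, where a vinylogous ester must be cleaved beside the acetate. About half of the longer sequence is redox or protecting-group adjustment.
- The chosen plan never leaves the quinone level and uses no protecting group.

**Alternative 2:** the cuts are the ring bonds C1–C2 and C3–C4, a ring synthesis by strain release.
- Forward step: (R)-2-undecyl-2,3-dihydrofuran A4, lithiated α to oxygen, adds to 3-methoxycyclobut-3-ene-1,2-dione A5. The 4-hydroxycyclobutenone A6 opens on heating (4π) to a dienylketene, which closes (6π). Oxidation then gives a dihydrobenzofuran-4,7-dione whose temporary O–C2' ring ties O2 to the chain.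
- Regiochemistry is wrong. Organolithiums add to the carbonyl of A5 next to the methoxy-bearing carbon, because the other carbonyl is deactivated as a vinylogous ester. The methoxy group therefore ends on C6, giving (R)-6-methoxy-2-undecyl-2,3-dihydrobenzofuran-4,7-dione A7, the wrong constitutional series.
- One oxygen would have to serve as both O2 and O2', and A4 needs several steps from A2.
- The opposite polarity, the chain as carbanion on a squarate, fails through β-elimination. The run-up costs more than the ring expansion gains.

**Alternative 3:** the cut is C3–C1' together with a temporary O2–C2' bond.
- Forward step: Mn(III)- or Ce(IV)-mediated oxidative [3+2] annulation of 2-hydroxy-5-methoxy-1,4-benzoquinone A8 with tridec-1-ene A9 gives 5-methoxy-2-undecyl-2,3-dihydrobenzofuran-4,7-dione A10.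
- In its favour: C3 selectivity is innate, since only the enol unit is oxidised, and the building blocks are the cheapest possible.
- Against it: C2' arises from a planar secondary radical or cation with nothing to bias it, so A10 is racemic.
- Opening the temporary ring needs attack at the flanked C2, while the C5 methoxy carbon is more accessible and would exchange first.
- A site-selective acetylation would still follow.

Key step: step 2

Assumption: 1 is taken as a catalogue compound of high enantiomeric purity. Replacing its CO2H by the ring leaves the CIP order O > CH2X > C11H23 > H unchanged, so (R)-1 corresponds to the (R)-target.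

## Steps

Step 1
Reactants: 1 (R)-3-hydroxytetradecanoic acid
Product: 2 (R)-3-acetoxytetradecanoic acid
Conditions: AcCl (3 equiv), CH2Cl2, 0 °C to rt; evaporation
Reagents that add atoms: acetyl chloride, CC(=O)Cl
Why: Base-free O-acylation of a secondary alcohol by an acyl chloride, as practised on unprotected α- and β-hydroxy acids; without base no E1cB loss of acetate towards the 2-enoic acid can start. The carbinol C–O bond is not touched, so the (R) configuration is retained.

Step 2
Reactants: 2 (R)-3-acetoxytetradecanoic acid; 3 2,5-dihydroxy-1,4-benzoquinone
Product: 5 (R)-1-(2,5-dihydroxy-3,6-dioxocyclohexa-1,4-dien-1-yl)tridecan-2-yl acetate, via 2-acetoxytridecyl radical 4 (not isolated)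
Conditions: AgNO3 (20 mol %), (NH4)2S2O8 (1.5 equiv, slow addition), 3 (3 equiv), MeCN–H2O (1:1), 65 °C
Reagents that add atoms: none
Why: This is a silver-catalysed peroxodisulfate decarboxylation (Kochi–Minisci type radical generation) coupled to homolytic substitution of a quinone C–H, the reaction type long used to alkylate benzoquinones and hydroxyquinones with carboxylic acids. Ag(I) is oxidised to Ag(II), which takes one electron from the carboxylate of 2; loss of CO2 gives the primary radical 4, which adds to C3 of 3 to give a captodatively stabilised radical at C2 that is oxidised and deprotonated back to the quinone 5. No ring is closed and no stereocentre is made: C2' lies one atom from the radical centre, none of its four bonds is broken, and the configuration of 2 is carried over. Regioselectivity needs no control, because C3–H and C6–H of 3 are exchanged by the C2 axis of the ring and the oxygen-bearing carbons do not take up the radical productively. Mono- over dialkylation is secured by the excess of cheap 3, which is separated afterwards through its insolubility in the lipophilic extract. The one rearrangement open to 4, the 1,2-acyloxy (Surzur–Tanner) shift to the secondary radical, is slow beside bimolecular capture by a quinone present in excess. The medium is acidic throughout, so loss of acetic acid through the C1' quinone methide cannot be triggered.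

Step 3
Reactants: 5 (R)-1-(2,5-dihydroxy-3,6-dioxocyclohexa-1,4-dien-1-yl)tridecan-2-yl acetate
Product: 6 (R)-1-(2-hydroxy-5-methoxy-3,6-dioxocyclohexa-1,4-dien-1-yl)tridecan-2-yl acetate (target, CNP0258436.1)
Conditions: HC(OMe)3 (2 equiv), CSA (10 mol %), MeOAc, 40 °C
Reagents that add atoms: trimethyl orthoformate, COC(OC)OC
Why: Acid-catalysed vinylogous esterification (addition–elimination of methanol at C5 of the protonated hydroxyquinone, the orthoester serving as methanol source and water scavenger), the standard way from cyclic 1,3-dicarbonyl enols and hydroxyquinones to their methyl ethers. C5 is flanked by C6–H whereas C2 is flanked by the chain at C3, which slows addition there and would force a C2 methoxy group out of conjugation, so rate and equilibrium both favour the 5-ether. Methyl acetate as solvent makes any acid-catalysed exchange at the C2' acetate degenerate, and C2' itself is not involved.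

## Compound list

1 | (R)-3-hydroxytetradecanoic acid | CCCCCCCCCCC[C@H](CC(=O)O)O | starting material
2 | (R)-3-acetoxytetradecanoic acid | CCCCCCCCCCC[C@H](CC(=O)O)OC(C)=O | intermediate
3 | 2,5-dihydroxy-1,4-benzoquinone | O=C1C=C(O)C(=O)C=C1O | starting material
4 | 2-acetoxytridecyl radical, acetoxy carbon configured in space as in 2 | CCCCCCCCCCC[C@H]([CH2])OC(C)=O | intermediate
5 | (R)-1-(2,5-dihydroxy-3,6-dioxocyclohexa-1,4-dien-1-yl)tridecan-2-yl acetate | CCCCCCCCCCC[C@H](CC1=C(O)C(=O)C=C(O)C1=O)OC(C)=O | intermediate
6 | (R)-1-(2-hydroxy-5-methoxy-3,6-dioxocyclohexa-1,4-dien-1-yl)tridecan-2-yl acetate | CCCCCCCCCCC[C@H](CC1=C(O)C(=O)C=C(OC)C1=O)OC(C)=O | target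

## Count and risks

Total step count: 3. Longest linear sequence: 3.

**Step 2 (key step).**
- The most likely failure is slow addition of the nucleophilic primary radical to C3 of a ring that carries two donor oxygens. Hydrogen abstraction, dimerisation and the acyloxy shift then gain ground.
- Meanwhile Ag(II) and sulfate radical anion may degrade the enol units of the excess quinone, the ring oxyanion may tie up silver, and the hot acidic water may begin to hydrolyse the acetate. A second alkylation at C6 is the lesser concern.
- The fallback inverts the polarity and uses the ring as the nucleophile. It sets out from 2 and comes back at 5.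
- Acid 2 is subjected to Hunsdiecker-type decarboxylative iodination (PhI(OAc)2, I2, hν) to give (R)-1-iodotridecan-2-yl acetate F1.
- Kornblum oxidation (AgBF4, DMSO, then Et3N) leads to (R)-1-oxotridecan-2-yl acetate F2.
- F2 is used at once, because its stereocentre is α to the aldehyde, in a three-component reductive alkylation of 3 with Hantzsch ester under amine catalysis in CH2Cl2. Knoevenagel condensation at the nucleophilic C3 is followed by conjugate hydride transfer, a known alkylation of this very ring, and gives 5.

**Step 3.**
- The most likely failures are methanolysis of the C2' acetate by the methanol released, partial etherification at O2, and double etherification if the reaction is pushed.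
- The fallback reverses the sense of the desymmetrisation: it overshoots under neutral conditions and comes back. It sets out from 5 and returns at 6.
- Exhaustive O-methylation with excess TMSCHN2 (toluene–MeOH, 0 °C) gives (R)-1-(2,5-dimethoxy-3,6-dioxocyclohexa-1,4-dien-1-yl)tridecan-2-yl acetate F3.
- The C2 methoxy group of F3, twisted out of conjugation by the C3 chain, is the more labile vinylogous ester. It is hydrolysed selectively with aqueous HClO4 in dioxane at rt to give 6.

**Step 1.**
- The most likely failure is self-acylation through activation of the free carboxyl group (oligoester formation), and elimination towards the conjugated acid on concentration.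
- The fallback masks the acid. It sets out from 1 and returns at 2.
- Alkylation with BnBr and KHCO3 in DMF gives benzyl (R)-3-hydroxytetradecanoate F4.
- Ac2O in pyridine gives benzyl (R)-3-acetoxytetradecanoate F5.
- Hydrogenolysis (H2, Pd/C, EtOAc) releases 2.

## Further compounds

F1 | step 2 | (R)-1-iodotridecan-2-yl acetate | CCCCCCCCCCC[C@H](CI)OC(C)=O
F2 | step 2 | (R)-1-oxotridecan-2-yl acetate | CCCCCCCCCCC[C@H](C=O)OC(C)=O
F3 | step 3 | (R)-1-(2,5-dimethoxy-3,6-dioxocyclohexa-1,4-dien-1-yl)tridecan-2-yl acetate | CCCCCCCCCCC[C@H](CC1=C(OC)C(=O)C=C(OC)C1=O)OC(C)=O
F4 | step 1 | benzyl (R)-3-hydroxytetradecanoate | CCCCCCCCCCC[C@H](CC(=O)OCc1ccccc1)O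
F5 | step 1 | benzyl (R)-3-acetoxytetradecanoate | CCCCCCCCCCC[C@H](CC(=O)OCc1ccccc1)OC(C)=O
A1 | alternative 1 | 1,2,4,5-tetramethoxybenzene | COc1cc(OC)c(OC)cc1OC
A2 | alternative 1 | (R)-2-undecyloxirane | CCCCCCCCCCC[C@@H]1CO1
A3 | alternative 1 | (R)-1-(2,3,5,6-tetramethoxyphenyl)tridecan-2-ol | CCCCCCCCCCC[C@H](Cc1c(OC)c(OC)cc(OC)c1OC)O
A4 | alternative 2 | (R)-2-undecyl-2,3-dihydrofuran | CCCCCCCCCCC[C@@H]1CC=CO1
A5 | alternative 2 | 3-methoxycyclobut-3-ene-1,2-dione | COC1=CC(=O)C1=O
A6 | alternative 2 | 4-hydroxy-3-methoxy-4-[(R)-5-undecyl-4,5-dihydrofuran-2-yl]cyclobut-2-en-1-one (carbinol epimers) | CCCCCCCCCCC[C@@H]1CC=C(O1)C1(O)C(OC)=CC1=O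
A7 | alternative 2 | (R)-6-methoxy-2-undecyl-2,3-dihydrobenzofuran-4,7-dione | CCCCCCCCCCC[C@@H]1CC2=C(O1)C(=O)C(OC)=CC2=O
A8 | alternative 3 | 2-hydroxy-5-methoxy-1,4-benzoquinone | COC1=CC(=O)C(O)=CC1=O
A9 | alternative 3 | tridec-1-ene | C=CCCCCCCCCCCC
A10 | alternative 3 | rac-5-methoxy-2-undecyl-2,3-dihydrobenzofuran-4,7-dione | CCCCCCCCCCCC1CC2=C(O1)C(=O)C=C(OC)C2=O
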